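Maple held a small charge of G, 0.990 M on 0.90 M of J, and after its reading at 15.0 h I had to decide whether to leave it until 50 h or stop it and recharge.

| flask | J | G | remark | time | volume of the second phase over the first |
|---|---|---|---|---|---|
| maple | 0.90 M | 0.99 M | the very flask that is asked about, followed so far |  |  |
| ash | 0.90 M | 2 M | run made earlier |  |  |
| flask | 0.90 M | 0.990 M |  | 50 h | 2.0 |

| run | time / h | J / % | X / % |
|---|---|---|---|
| maple | 1.00 | 98.0 | 1.0 |
| maple | 3.00 | 94.0 | 1.4 |
| maple | 5.00 | 89.2 | 3.5 |
| maple | 8.00 | 83.7 | 6.1 |
| maple | 12.0 | 77.1 | 9.3 |
| maple | 15.0 | 74.2 | 10.8 |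
| ash | 2.50 | 92.8 | 2.2 |
| ash | 6.00 | 83.4 | 9.4 |
| ash | 12.0 | 69.7 | 18.6 |
| ash | 20.0 | 58.2 | 25.8 |
| ash | 25.0 | 54.5 | 28.9 |
| ash | 40.0 | 49.0 | 34.7 |

(scatter of a reading: 0.5 percentage points)

- in the second phase: G; everything else is in the first
- charges count per volume of the first phase; a concentration in a rate is the amount of a species over the volume of its own phase; every rate counts per litre of the first phase
- the earlier runs hold the two phases in the same ratio of volumes as the flask asked about
- a reading or a percentage of J is of its free form alone

- the species in which most of what was charged as J, at 50 h sits (J / X)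
- the largest share itself, whichever of these holds it, in percent of the J charged

I took the last reading of ash as a guess at its end point and read two ratios from it, the first being X over J, divided by the G not yet turned into X, and the second the shortfall from the J charged, over J:

binding ratio = 0.420 M⁻¹; shortfall ratio = 0.333

Carried to the charge of maple, with G used one for one with X formed, these gave a quadratic for the end point:

end X = 20.3%; end J = 59.8%

I then integrated the fall of J as first-order closing on that end point, and the readings of maple at 8.00 h and 15.0 h gave a rate of 0.0725 h⁻¹, so the gap shrank to half in each closing half-time (a relaxation half-life, in the usual term) of 9.56 h: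

J at 50 h = 59.8% + (74.2% − 59.8%) × exp(−0.0725 h⁻¹ × 35.0 h) = 61.0%

That left 1.2 percentage points of J still to fall, with J above X, so I decided to leave maple until 50 h and recharge nothing.

The forecast said J at 61%: “Most remains as free J”.

The flask maple gave J at 60.0%, with X at 20.4%, and the forecast held.

    J + D ⇌ X (K = 6.00 M⁻¹, k = 0.350 M⁻¹ h⁻¹)
    J ⇌ Z (K = 0.330, k = 0.0160 h⁻¹)
    D ⇌ G, rate k3*([D] - [G]/K3) per volume of the first phase (partition coefficient = 5.80, kL = 0.250 h⁻¹)

In maple, half of the turnover of J and D into X up to 50 h was done by 13.1 h, while G stood between 92.9% of its own charge at 5.00 h and 80.1% at 25.0 h, and J went to Z over the same hours, a net 19.6% of the J charged by 50 h. My closing half-time counted 3.66 half-times after the last reading, leaving 7.91% of the gap; the computed J, with 58.6% at ten times the time, leaves 9.06%.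

For the neighbour, the same flask left until 30 h, the closing half-time gave 64.7% of J. The computed flask gave 64.1%.

(Readings and results were generated by integration for an exercise; scatter was added.)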